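**Plan**
Retrosynthesis: the C2=C3 double bond is cut first, back to a nine-membered sulfone with sulfur between C2 and C3; then S–C2 (thioether ring closure), S–C3 (thioacetate for hydroxyl), C8–C9 (cyclopentenyllithium plus aldehyde), C10–C11 and C9–C10 (cyclopropane CH2 and formaldehyde), C23–C24 (enolate alkylation) and ring C (annulation).
Forward: rings D and C are made first as an octalone; the C23 chain and the C10 quaternary centre are added; ring A is joined at C9; the nine-membered thiacycle is closed; ring B appears last by ring contraction.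
Stereochemistry: C14 from a chiral-imine Michael addition; C22 and C23 from dissolving-metal reduction and equatorial alkylation; C10 from cyclopropanation on the face opposite the axial C14 methyl group.
C3 comes from an oxazaborolidine reduction and is relayed to C9 (chelation-controlled hydride) and from C9 to C6 and C8 (hydroxyl-directed hydrogenation); C2 and C3 are erased at the end.
Enabling feature: C2=C3 is tetrasubstituted, exocyclic to ring A and necessarily cis inside eight-membered ring B, and C2 and C3 can each carry sulfur and one hydrogen, so a sulfone bridge between them can leave as SO2 and write exactly this bond.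

Key step: step 26

Remark on numbering: carbons are C1–C25 in the order written in the target SMILES (C1, C7, C11, C15, C19, C20 are methyl carbons); β is the face of the flat-drawn skeleton carrying the C14 methyl group, α the other face; for ring A before ring closure the letters are those the substituents will have in the tetracycle.
Assumption: the configurations at C2 and C3 of the sulfone disappear in the key step, so they are fixed as (2R) and 3β-S only to keep every intermediate a single isomer.
Assumption: the sense of induction in step 2 is taken from the parent 2-methylcyclohexanone case, where the (S)-amine leads to the (R)-ketone.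

Step 1
Reactants: 1 3,3-dimethylcyclohexanone
Product: 2 (±)-2,5,5-trimethylcyclohexanone
Conditions: LiN(i-Pr)2, THF, −78 °C; MeI, −78 to 0 °C
Reagents that add atoms: iodomethane, CI
Why: Kinetic enolate alkylation: the base removes a C6 proton, remote from the quaternary C3 that shields C2, and the new α-centre need not be controlled because it is equilibrated through the enamine in step 2.

Step 2
Reactants: 2 (±)-2,5,5-trimethylcyclohexanone; 3 methyl vinyl ketone
Product: 6 (S)-2,5,5-trimethyl-2-(3-oxobutyl)cyclohexanone, via ketimine 4 (not isolated), via Michael-adduct ketimine 5 (not isolated)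
Conditions: (R)-1-phenylethylamine, TsOH (cat.), toluene, reflux, −H2O; then 3, THF, 25 °C; then 10% aq. AcOH, 25 °C
Reagents that add atoms: water, O
Why: Deracemising Michael addition of a chiral ketimine: the more substituted secondary enamine tautomer adds to the enone through a compact aza-ene-type transition state on the face anti to the phenyl group, which sets the quaternary centre (C14 of the target), and hydrolysis frees the diketone.

Step 3
Reactants: 6 (S)-2,5,5-trimethyl-2-(3-oxobutyl)cyclohexanone
Product: 7 (S)-4a,7,7-trimethyl-4,4a,5,6,7,8-hexahydronaphthalen-2(3H)-one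
Conditions: NaOMe, MeOH, 60 °C
Reagents that add atoms: none
Why: Intramolecular aldol condensation (the ring-closing half of a Robinson annulation): the methyl ketone enolate attacks the ring carbonyl and dehydration gives the conjugated octalone (rings C and D) without touching the quaternary centre.

Step 4
Reactants: 8 (S)-butane-1,3-diol
Product: 9 (S)-4-iodobutan-2-ol
Conditions: I2, PPh3, imidazole, CH2Cl2, 0 °C
Reagents that add atoms: iodine, II
Why: Appel-type iodination reacts with the primary hydroxyl much faster than with the secondary one and leaves the stereocentre alone.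

Step 5
Reactants: 9 (S)-4-iodobutan-2-ol
Product: 10 (S)-tert-butyl[(4-iodobutan-2-yl)oxy]dimethylsilane
Conditions: TBSCl, imidazole, CH2Cl2, 0 to 25 °C
Reagents that add atoms: tert-butyldimethylsilyl chloride, CC(C)(C)[Si](C)(C)Cl
Why: Silyl ether formation protects the secondary alcohol for the organometallic steps that follow; the configuration is unchanged.

Step 6
Reactants: 7 (S)-octalone; 10 (S)-silyloxy iodide
Product: 12 trans-decalone carrying the 23α side chain, via lithium enolate 11 (not isolated)
Conditions: Li, NH3(l)/THF, t-BuOH (1 equiv), −78 °C; isoprene; NH3 evaporated; 10, THF/DMPU, −20 to 25 °C; then NaOMe, MeOH, 25 °C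
Reagents that add atoms: none
Why: Birch-type reductive alkylation of an enone: electron transfer and axial protonation at C22 give the trans-fused lithium enolate regiospecifically, SN2 alkylation by the primary iodide occurs at C23, and equilibration with NaOMe leaves the chain equatorial (23α, cis to 22α-H).

Step 7
Reactants: 12 trans-decalone
Product: 13 2,4,6-triisopropylbenzenesulfonylhydrazone of 12
Conditions: 2,4,6-triisopropylbenzenesulfonyl hydrazide, HCl (cat.), THF, 25 °C
Reagents that add atoms: 2,4,6-triisopropylbenzenesulfonyl hydrazide, CC(C)c1cc(C(C)C)c(S(=O)(=O)NN)c(C(C)C)c1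
Why: Sulfonylhydrazone formation at the only carbonyl group, with the N–N bond anti to the substituted C23, prepares the regioselective Shapiro reaction.

Step 8
Reactants: 13 trisylhydrazone
Product: 15 allylic alcohol (C10 hydroxymethyl; C10=C12), via alkenyllithium 14 (not isolated)
Conditions: n-BuLi (2.5 equiv), THF/TMEDA, −78 to 0 °C; (CH2O)n, 0 to 25 °C
Reagents that add atoms: paraformaldehyde (as formaldehyde), C=O
Why: Shapiro reaction: double deprotonation occurs on the less substituted C12 side, loss of sulfinate and N2 gives the C10 alkenyllithium, and its addition to formaldehyde installs C9 without affecting C23 or the ring fusion.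

Step 9
Reactants: 15 allylic alcohol
Product: 16 cyclopropylcarbinol (10α,12α-methylene)
Conditions: Et2Zn, CH2I2, CH2Cl2, 0 to 25 °C
Reagents that add atoms: diiodomethane, ICI
Why: Hydroxyl-accelerated Simmons–Smith cyclopropanation: the zinc carbenoid adds to the α face of the C10=C12 bond because the axial 14β-methyl group, 1,3 to C12, shields the β face, so the new CH2 (future C11) is 10α.

Step 10
Reactants: 16 cyclopropylcarbinol
Product: 17 neopentyl alcohol (10α-methyl; 10β-hydroxymethyl)
Conditions: H2 (3 atm), PtO2, AcOH, 25 °C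
Reagents that add atoms: none
Why: Catalytic hydrogenolysis of a cyclopropane cleaves the least hindered CH2–C12 bond, which turns the α-CH2 into the axial 10α-methyl group with retention at C10 and leaves the hydroxymethyl group equatorial.

Step 11
Reactants: 17 neopentyl alcohol
Product: 18 aldehyde (10β-CHO)
Conditions: Dess–Martin periodinane, NaHCO3, CH2Cl2, 25 °C
Reagents that add atoms: none
Why: Dess–Martin oxidation of the primary alcohol gives the non-enolisable aldehyde without risk to the quaternary centre.

Step 12
Reactants: 19 3-methylcyclopent-2-en-1-one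
Product: 21 2-bromo-3-methylcyclopent-2-en-1-one, via dibromoketone 20 (not isolated)
Conditions: Br2, CH2Cl2, 0 °C; then Et3N, 0 to 25 °C
Reagents that add atoms: bromine, BrBr
Why: Bromination–dehydrobromination of an enone: addition of Br2 and E1cB loss of HBr with Et3N give the α-bromo enone.

Step 13
Reactants: 21 2-bromo-3-methylcyclopent-2-en-1-one
Product: 22 (R)-2-bromo-3-methylcyclopent-2-en-1-ol
Conditions: (S)-2-methyl-CBS-oxazaborolidine (0.2 equiv), BH3·SMe2, THF, −20 °C
Reagents that add atoms: none
Why: Corey–Bakshi–Shibata reduction: the bromoalkenyl arm behaves as the large substituent, so the (S)-oxazaborolidine–borane complex should deliver hydride to the face that gives the (R)-carbinol, the future 3α-oxygen.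

Step 14
Reactants: 22 (R)-2-bromo-3-methylcyclopent-2-en-1-ol
Product: 23 (R)-bromide 4-methoxybenzyl ether
Conditions: NaH, 4-methoxybenzyl chloride, Bu4NI (cat.), THF/DMF, 0 to 25 °C
Reagents that add atoms: 4-methoxybenzyl chloride, COc1ccc(CCl)cc1
Why: Williamson ether synthesis; the PMB ether is inert to alkyllithiums, can chelate Li+ in step 17 and is removed oxidatively in step 20.

Step 15
Reactants: 23 (R)-bromide 4-methoxybenzyl ether; 18 aldehyde
Product: 25 C9-epimeric allylic alcohols, via cyclopentenyllithium 24 (not isolated)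
Conditions: t-BuLi (2 equiv), THF, −78 °C; then 18, −78 to −40 °C
Reagents that add atoms: none
Why: Bromine–lithium exchange and 1,2-addition of the cyclopentenyllithium to the non-enolisable aldehyde form the C8–C9 bond (β-elimination of the ether would need a cyclic allene), and the C9 configuration is not relied upon because the carbinol is oxidised in step 16.

Step 16
Reactants: 25 C9-epimeric allylic alcohols
Product: 26 enone (C9 ketone)
Conditions: Dess–Martin periodinane, NaHCO3, CH2Cl2, 25 °C
Reagents that add atoms: none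
Why: Dess–Martin oxidation converges both C9 epimers to one enone, which has no hydrogen at C10 to epimerise.

Step 17
Reactants: 26 enone
Product: 27 allylic alcohol carrying the C9 configuration of the target
Conditions: LiAlH4, LiI, Et2O, −78 °C
Reagents that add atoms: none
Why: Chelation-controlled 1,3-syn reduction of a β-alkoxy ketone: Li+ bridges the C9 carbonyl and the 3α ether oxygen, which turns the bulky C10 residue to the opposite face of ring A, and hydride enters from the C3 side because the other half-space is closed by the C6 methyl group.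

Step 18
Reactants: 27 allylic alcohol
Product: 28 saturated alcohol (6β-H; 8β-H)
Conditions: H2 (1 atm), [Ir(cod)(PCy3)(py)]PF6 (20 mol%), CH2Cl2, 25 °C
Reagents that add atoms: none
Why: Hydroxyl-directed homogeneous hydrogenation of a tetrasubstituted alkene with cationic iridium: with the C9–H bond eclipsing the ring plane next to the C6 methyl group (allylic 1,3-strain) the hydroxyl lies over the β face, the 3α ether blocks the α face, and syn delivery of H2 sets 6β-H and 8β-H.

Step 19
Reactants: 28 saturated alcohol
Product: 29 C9 tert-butyldimethylsilyl ether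
Conditions: TBSOTf, 2,6-lutidine, CH2Cl2, 0 to 25 °C
Reagents that add atoms: tert-butyldimethylsilyl trifluoromethanesulfonate, CC(C)(C)[Si](C)(C)OS(=O)(=O)C(F)(F)F
Why: Silylation of the hindered secondary alcohol with the silyl triflate protects C9 against oxidative acetal formation in step 20 and against alkoxide chemistry in the key step.

Step 20
Reactants: 29 C9 silyl ether
Product: 30 ring A alcohol (3α-OH)
Conditions: DDQ, CH2Cl2/pH 7 buffer, 0 to 25 °C
Reagents that add atoms: none
Why: Oxidative cleavage of the PMB ether (benzylic hydride abstraction and hydrolysis of the oxocarbenium ion) frees the 3α-alcohol while both silyl ethers are inert.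

Step 21
Reactants: 30 ring A alcohol
Product: 31 3β-thioacetate
Conditions: PPh3, DIAD, AcSH, THF, 0 to 25 °C
Reagents that add atoms: thioacetic acid, CC(=O)S
Why: Mitsunobu reaction: the activated 3α-oxygen is displaced with inversion by thioacetate entering on the β face, anti to the C8 substituent.

Step 22
Reactants: 31 3β-thioacetate
Product: 32 hydroxy thioacetate (free C2 hydroxyl)
Conditions: HF·pyridine, pyridine, THF, 0 to 25 °C
Reagents that add atoms: none
Why: Buffered fluoride desilylation cleaves the unhindered C2 silyl ether, while the C9 ether, flanked by quaternary C10 and tertiary C8, and the thioester survive.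

Step 23
Reactants: 32 hydroxy thioacetate
Product: 33 mesylate thioacetate
Conditions: MsCl, Et3N, CH2Cl2, −20 to 0 °C
Reagents that add atoms: methanesulfonyl chloride, CS(=O)(=O)Cl
Why: Sulfonylation of the secondary alcohol with retention at C2 provides the leaving group for ring closure.

Step 24
Reactants: 33 mesylate thioacetate
Product: 35 nine-membered sulfide, via caesium thiolate 34 (not isolated)
Conditions: Cs2CO3, MeOH/DMF (degassed), 45 °C, slow addition (high dilution)
Reagents that add atoms: none
Why: Caesium thiolate ring closure: methanolysis of the thioacetate frees the thiolate, which displaces the secondary mesylate by intramolecular SN2 attack (9-exo-tet) with inversion at C2, helped by the gauche arrangement of the C9 and C24 arms on ring C.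

Step 25
Reactants: 35 nine-membered sulfide
Product: 36 nine-membered sulfone
Conditions: mCPBA (2.5 equiv), NaHCO3, CH2Cl2, 0 to 25 °C
Reagents that add atoms: 3-chloroperoxybenzoic acid, OOC(=O)c1cccc(Cl)c1
Why: Peracid oxidation of the sulfide through the sulfoxide to the sulfone; no other oxidisable group is present.

Step 26
Reactants: 36 nine-membered sulfone
Product: 39 target tert-butyldimethylsilyl ether, via α-bromo sulfone 37 (not isolated), via episulfone 38 (not isolated)
Conditions: KOH/Al2O3, CBr2F2, t-BuOH/CH2Cl2, 5 to 25 °C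
Reagents that add atoms: none
Why: KOH on Al2O3 deprotonates a sulfonyl α-carbon (C2 or C3), the carbanion is brominated by CBr2F2, deprotonation at the other α-carbon is followed by 1,3-displacement of bromide to the episulfone, and cheletropic loss of SO2 leaves the C2=C3 double bond. The closest known reaction type is the Ramberg–Bäcklund reaction with in situ halogenation, which converts di-sec-alkyl and medium-ring sulfones into tetrasubstituted and cyclic alkenes. Ring B is not closed directly: the C2–C3 bond forms in a 3-exo-tet closure to the thiirane dioxide, and extrusion of SO2 contracts the nine-membered thiacycle to the eight-membered carbocycle. No stereocentre is created; C2 and C3 become trigonal, and the double bond is cis within ring B because only the cis-fused episulfone is attainable on an eight-membered ring. The step needs only α-halogenation, at either sulfonyl carbon, and tolerance of base: no carbonyl flanks C8, so the cis C6/C8 relation is safe, the silylated C9 oxygen cannot act as an alkoxide, and difluorocarbene from CBr2F2 should not add to the hindered tetrasubstituted alkene.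

Step 27
Reactants: 39 target tert-butyldimethylsilyl ether
Product: 40 target alcohol CNP0399382.1
Conditions: Bu4NF, THF, 60 °C
Reagents that add atoms: none
Why: Fluoride-mediated cleavage of the hindered silyl ether at elevated temperature gives the target without acid, so the tetrasubstituted double bond cannot migrate.

**Compound list**
1 | 3,3-dimethylcyclohexanone | CC1(C)CCCC(=O)C1 | starting material
2 | (±)-2,5,5-trimethylcyclohexanone | CC1CCC(C)(C)CC1=O | intermediate
3 | methyl vinyl ketone (but-3-en-2-one) | CC(=O)C=C | starting material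
4 | N-[(R)-1-phenylethyl] ketimine of 2 (ring C2 unspecified; not isolated) | C[C@@H](N=C1CC(C)(C)CCC1C)c1ccccc1 | intermediate
5 | N-[(R)-1-phenylethyl] ketimine of (S)-2,5,5-trimethyl-2-(3-oxobutyl)cyclohexanone (not isolated) | C[C@@H](N=C1CC(C)(C)CC[C@@]1(C)CCC(C)=O)c1ccccc1 | intermediate
6 | (S)-2,5,5-trimethyl-2-(3-oxobutyl)cyclohexanone | C[C@@]1(CCC(C)=O)CCC(C)(C)CC1=O | intermediate
7 | (S)-4a,7,7-trimethyl-4,4a,5,6,7,8-hexahydronaphthalen-2(3H)-one (rings C and D; C10 carbonyl, C22=C23, 14β-CH3) | C[C@]12CCC(=O)C=C1CC(C)(C)CC2 | intermediate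
8 | (S)-butane-1,3-diol | C[C@H](O)CCO | starting material
9 | (S)-4-iodobutan-2-ol | C[C@H](O)CCI | intermediate
10 | (S)-tert-butyl[(4-iodobutan-2-yl)oxy]dimethylsilane | C[C@H](O[Si](C)(C)C(C)(C)C)CCI | intermediate
11 | lithium enolate of the trans-fused decalone (C10–OLi, C10=C23, 22α-H, 14β-CH3; not isolated) | [Li]OC1=C[C@@H]2CC(C)(C)CC[C@@]2(C)CC1 | intermediate
12 | trans-decalin-10-one with 14β-CH3, 18,18-dimethyl, 22α-H, 23β-H and the equatorial 23α (S)-3-(tert-butyldimethylsilyloxy)butyl chain (C24, C25, C2, C1) | O=C1CC[C@]2(C)CCC(C)(C)C[C@H]2[C@@H]1CC[C@H](C)O[Si](C)(C)C(C)(C)C | intermediate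
13 | 2,4,6-triisopropylbenzenesulfonylhydrazone of 12 (N–N anti to C23) | CC(C)c1cc(C(C)C)c(S(=O)(=O)N/N=C2\CC[C@]3(C)CCC(C)(C)C[C@H]3[C@@H]2CC[C@H](C)O[Si](C)(C)C(C)(C)C)c(C(C)C)c1 | intermediate
14 | C10 alkenyllithium (C10=C12) of the decalin (not isolated) | [Li]C1=CC[C@]2(C)CCC(C)(C)C[C@H]2[C@@H]1CC[C@H](C)O[Si](C)(C)C(C)(C)C | intermediate
15 | allylic alcohol: 10-(hydroxymethyl)-Δ10(12)-octalin with 14β-CH3, 22α-H and the 23α side chain | OCC1=CC[C@]2(C)CCC(C)(C)C[C@H]2[C@@H]1CC[C@H](C)O[Si](C)(C)C(C)(C)C | intermediate
16 | cyclopropylcarbinol: 10α,12α-methylene bridge, 10β-CH2OH | OC[C@@]12C[C@@H]1C[C@]3(C)CCC(C)(C)C[C@H]3[C@@H]2CC[C@H](C)O[Si](C)(C)C(C)(C)C | intermediate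
17 | neopentyl alcohol: 10α-CH3 (axial), 10β-CH2OH (equatorial) | OC[C@@]1(C)CC[C@]2(C)CCC(C)(C)C[C@H]2[C@@H]1CC[C@H](C)O[Si](C)(C)C(C)(C)C | intermediate
18 | aldehyde: 10α-CH3, 10β-CHO (C9) | O=C[C@@]1(C)CC[C@]2(C)CCC(C)(C)C[C@H]2[C@@H]1CC[C@H](C)O[Si](C)(C)C(C)(C)C | intermediate
19 | 3-methylcyclopent-2-en-1-one | CC1=CC(=O)CC1 | starting material
20 | 2,3-dibromo-3-methylcyclopentanone (not isolated; configuration not defined) | CC1(Br)CCC(=O)C1Br | intermediate
21 | 2-bromo-3-methylcyclopent-2-en-1-one | CC1=C(Br)C(=O)CC1 | intermediate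
22 | (R)-2-bromo-3-methylcyclopent-2-en-1-ol | O[C@@H]1CCC(C)=C1Br | intermediate
23 | (R)-2-bromo-3-methylcyclopent-2-en-1-yl 4-methoxybenzyl ether | COc1ccc(CO[C@@H]2CCC(C)=C2Br)cc1 | intermediate
24 | cyclopentenyllithium from 23 (lithium at C8; not isolated) | COc1ccc(CO[C@@H]2CCC(C)=C2[Li])cc1 | intermediate
25 | coupled allylic alcohols, both C9 epimers (ring A cyclopentene with 3α-OPMB joined through C9 to C10 of the decalin) | COc1ccc(CO[C@@H]2CCC(C)=C2C(O)[C@@]2(C)CC[C@]3(C)CCC(C)(C)C[C@H]3[C@@H]2CC[C@H](C)O[Si](C)(C)C(C)(C)C)cc1 | intermediate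
26 | enone: C9 ketone between C10 and the C8=C6 cyclopentene, 3α-OPMB | COc1ccc(CO[C@@H]2CCC(C)=C2C(=O)[C@@]2(C)CC[C@]3(C)CCC(C)(C)C[C@H]3[C@@H]2CC[C@H](C)O[Si](C)(C)C(C)(C)C)cc1 | intermediate
27 | allylic alcohol with the C9 carbinol configured as in 40 (1,3-syn to the 3α ether) | COc1ccc(CO[C@@H]2CCC(C)=C2[C@@H](O)[C@@]2(C)CC[C@]3(C)CCC(C)(C)C[C@H]3[C@@H]2CC[C@H](C)O[Si](C)(C)C(C)(C)C)cc1 | intermediate
28 | saturated alcohol: ring A all-cis (3α-OPMB, 6α-CH3, 8α side chain; 6β-H, 8β-H), free C9 hydroxyl | COc1ccc(CO[C@@H]2CC[C@H](C)[C@@H]2[C@@H](O)[C@@]2(C)CC[C@]3(C)CCC(C)(C)C[C@H]3[C@@H]2CC[C@H](C)O[Si](C)(C)C(C)(C)C)cc1 | intermediate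
29 | C9 tert-butyldimethylsilyl ether of 28 | COc1ccc(CO[C@@H]2CC[C@H](C)[C@@H]2[C@@H](O[Si](C)(C)C(C)(C)C)[C@@]2(C)CC[C@]3(C)CCC(C)(C)C[C@H]3[C@@H]2CC[C@H](C)O[Si](C)(C)C(C)(C)C)cc1 | intermediate
30 | ring A alcohol: 3α-OH, C9 and C2 silyl ethers | O[C@@H]1CC[C@H](C)[C@@H]1[C@@H](O[Si](C)(C)C(C)(C)C)[C@@]1(C)CC[C@]2(C)CCC(C)(C)C[C@H]2[C@@H]1CC[C@H](C)O[Si](C)(C)C(C)(C)C | intermediate
31 | 3β-thioacetate (sulfur trans to the C8 side chain) | CC(=O)S[C@H]1CC[C@H](C)[C@@H]1[C@@H](O[Si](C)(C)C(C)(C)C)[C@@]1(C)CC[C@]2(C)CCC(C)(C)C[C@H]2[C@@H]1CC[C@H](C)O[Si](C)(C)C(C)(C)C | intermediate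
32 | hydroxy thioacetate: free (2S)-hydroxyl, C9 silyl ether | CC(=O)S[C@H]1CC[C@H](C)[C@@H]1[C@@H](O[Si](C)(C)C(C)(C)C)[C@@]1(C)CC[C@]2(C)CCC(C)(C)C[C@H]2[C@@H]1CC[C@H](C)O | intermediate
33 | (2S)-mesylate thioacetate | CC(=O)S[C@H]1CC[C@H](C)[C@@H]1[C@@H](O[Si](C)(C)C(C)(C)C)[C@@]1(C)CC[C@]2(C)CCC(C)(C)C[C@H]2[C@@H]1CC[C@H](C)OS(C)(=O)=O | intermediate
34 | caesium 3β-thiolate of the (2S)-mesylate (not isolated) | [Cs+].[S-][C@H]1CC[C@H](C)[C@@H]1[C@@H](O[Si](C)(C)C(C)(C)C)[C@@]1(C)CC[C@]2(C)CCC(C)(C)C[C@H]2[C@@H]1CC[C@H](C)OS(C)(=O)=O | intermediate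
35 | nine-membered sulfide: sulfur bridging (2R)-C2 and 3β-C3, C9 silyl ether | C[C@H]1S[C@H]2CC[C@H](C)[C@@H]2[C@@H](O[Si](C)(C)C(C)(C)C)[C@@]2(C)CC[C@]3(C)CCC(C)(C)C[C@H]3[C@@H]2CC1 | intermediate
36 | nine-membered sulfone, C9 silyl ether (key-step precursor) | C[C@H]1S(=O)(=O)[C@H]2CC[C@H](C)[C@@H]2[C@@H](O[Si](C)(C)C(C)(C)C)[C@@]2(C)CC[C@]3(C)CCC(C)(C)C[C@H]3[C@@H]2CC1 | intermediate
37 | α-bromo sulfone (bromine at C2, configuration there not defined; bromination at C3 would serve equally; not isolated) | CC1(Br)S(=O)(=O)[C@H]2CC[C@H](C)[C@@H]2[C@@H](O[Si](C)(C)C(C)(C)C)[C@@]2(C)CC[C@]3(C)CCC(C)(C)C[C@H]3[C@@H]2CC1 | intermediate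
38 | episulfone: thiirane 1,1-dioxide cis-fused across C2–C3 (drawn with sulfur kept on the β face of ring A; the other cis-fused isomer gives the same alkene; not isolated) | C[C@]12S(=O)(=O)[C@]13CC[C@H](C)[C@@H]3[C@@H](O[Si](C)(C)C(C)(C)C)[C@@]3(C)CC[C@]4(C)CCC(C)(C)C[C@H]4[C@@H]3CC2 | intermediate
39 | target tert-butyldimethylsilyl ether: (Z)-C2=C3, rings A–D complete | C/C1=C2\CC[C@H](C)[C@@H]2[C@@H](O[Si](C)(C)C(C)(C)C)[C@@]2(C)CC[C@]3(C)CCC(C)(C)C[C@H]3[C@@H]2CC1 | intermediate
40 | target CNP0399382.1: (Z)-C2=C3, 6α-CH3, 8β-H, 9β-OH, 10α-CH3, 14β-CH3, 22α-H, 23β-H | C/C1=C2\CC[C@H](C)[C@@H]2[C@@H](O)[C@@]2(C)CC[C@]3(C)CCC(C)(C)C[C@H]3[C@@H]2CC1 | target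

**Step count**
Total: 27 steps. Longest linear sequence: 22 steps (steps 1–3, 6–11 and 15–27).

**Steps most likely to fail**

Step 24, closure of the nine-membered thioether. What may go wrong: intermolecular thioether and disulfide formation, or E2 loss of the mesylate, outruns the entropically and transannularly disfavoured medium-ring closure. Fallback: the ring is closed through the other carbon–sulfur bond, with the roles of the two carbons exchanged. Setting out from alcohol 30, mesylation (MsCl, Et3N) gives the 3α-mesylate F1, and buffered HF·pyridine frees the C2 hydroxyl to give the hydroxy mesylate F2. A Mitsunobu reaction with thioacetic acid gives the inverted (2R)-thioacetate F3, and methanolysis with Cs2CO3 under high dilution releases the caesium thiolate F4. This unhindered nucleophile attacks the cyclopentyl mesylate from the open β face, and inversion at C3 returns sulfide 35.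

Step 18, directed hydrogenation. What may go wrong: the catalyst fails to bind the crowded tetrasubstituted double bond, or hydrogen is delivered to the α face because the hydroxyl does not sit over the β face in the reacting conformer. Fallback: face control is handed to the 3α ether on the conjugated ketone, and C9 is set afterwards. Setting out from enone 26, heterogeneous hydrogenation (H2, Rh/Al2O3, EtOAc) should add hydrogen anti to the ether and give the all-cis saturated ketone F5. Chelation-controlled reduction (LiAlH4, LiI, Et2O, −78 °C), with hydride attacking the convex face of the cis-fused lithium chelate, should then give the 1,3-syn alcohol, which is compound 28.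

Step 26, Ramberg–Bäcklund contraction. What may go wrong: halogenation of the two hindered methine carbanions is slow, so that base-induced side reactions and carbene trapping compete. Fallback: the halogen is introduced at the sulfide oxidation level, where no carbanion is needed. Setting out from sulfide 35, N-chlorosuccinimide (CCl4, 25 °C) gives the α-chloro sulfide F6 through the chlorosulfonium ion, and mCPBA gives the α-chloro sulfone F7. KOt-Bu in THF (−20 °C) then effects the 1,3-elimination to episulfone 38 and loss of SO2, which returns silyl ether 39.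

Further compounds
F1 | step 24 | 3α-mesylate of alcohol 30 (C9 and C2 silyl ethers retained) | CS(=O)(=O)O[C@@H]1CC[C@H](C)[C@@H]1[C@@H](O[Si](C)(C)C(C)(C)C)[C@@]1(C)CC[C@]2(C)CCC(C)(C)C[C@H]2[C@@H]1CC[C@H](C)O[Si](C)(C)C(C)(C)C
F2 | step 24 | hydroxy mesylate: 3α-mesylate with free (2S)-hydroxyl | CS(=O)(=O)O[C@@H]1CC[C@H](C)[C@@H]1[C@@H](O[Si](C)(C)C(C)(C)C)[C@@]1(C)CC[C@]2(C)CCC(C)(C)C[C@H]2[C@@H]1CC[C@H](C)O
F3 | step 24 | (2R)-thioacetate of the 3α-mesylate | CS(=O)(=O)O[C@@H]1CC[C@H](C)[C@@H]1[C@@H](O[Si](C)(C)C(C)(C)C)[C@@]1(C)CC[C@]2(C)CCC(C)(C)C[C@H]2[C@@H]1CC[C@@H](C)SC(C)=O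
F4 | step 24 | caesium (2R)-thiolate of the 3α-mesylate (not isolated) | [Cs+].CS(=O)(=O)O[C@@H]1CC[C@H](C)[C@@H]1[C@@H](O[Si](C)(C)C(C)(C)C)[C@@]1(C)CC[C@]2(C)CCC(C)(C)C[C@H]2[C@@H]1CC[C@@H](C)[S-]
F5 | step 18 | all-cis saturated C9 ketone (3α-OPMB, 6β-H, 8β-H) | COc1ccc(CO[C@@H]2CC[C@H](C)[C@@H]2C(=O)[C@@]2(C)CC[C@]3(C)CCC(C)(C)C[C@H]3[C@@H]2CC[C@H](C)O[Si](C)(C)C(C)(C)C)cc1
F6 | step 26 | α-chloro sulfide (chlorine at C2, configuration there not defined) | CC1(Cl)S[C@H]2CC[C@H](C)[C@@H]2[C@@H](O[Si](C)(C)C(C)(C)C)[C@@]2(C)CC[C@]3(C)CCC(C)(C)C[C@H]3[C@@H]2CC1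
F7 | step 26 | α-chloro sulfone (chlorine at C2, configuration there not defined) | CC1(Cl)S(=O)(=O)[C@H]2CC[C@H](C)[C@@H]2[C@@H](O[Si](C)(C)C(C)(C)C)[C@@]2(C)CC[C@]3(C)CCC(C)(C)C[C@H]3[C@@H]2CC1
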